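The earlier runs and the new flask were computed from invented constants; noise was put on by code.

Read the floor off the earlier runs before you charge the next flask: the decision is whether to add Z, how much X to charge, and when to stop.

| flask | X | Z | remark | time |
|---|---|---|---|---|
| autumn | 10 mM (fed, over 80 s) | 0.20 mM | run made earlier |  |
| noon | 15 mM (fed, over 80 s) | 0.20 mM | run made earlier |  |
| dawn | 20 mM (fed, over 80 s) | 0.30 mM | run made earlier |  |
| flask | 20 mM (fed, over 80 s) | 0.20 mM |  | 5.0 min |

- autumn (time / min: Q / %, X / %): 0.833: 0, 62.7; 1.50: 11.3, 87.9; 2.50: 17.3, 82.1; 3.00: 18.9, 82.7; 4.00: 17.5, 82.8; 5.00: 17.4, 82.4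
- noon (time / min: Q / %, X / %): 0.417: 0.5, 31.4; 0.667: 0.3, 50.6; 1.00: 8.6, 67.3; 2.00: 43.6, 55.6; 3.00: 45.3, 54.5; 5.00: 45.1, 54.8
- dawn (time / min: Q / %, X / %): 0.417: 0, 30.6; 0.833: 10.8, 51.4; 1.33: 45.5, 54.2; 2.50: 59.3, 40.7; 5.00: 59.6, 41.7

(each reading ± 0.5 percentage points)

- the average divides the monomer in chains by the number of chains begun, living and dead together
- reactions considered so far: Q + G -> X + G; X + G -> Q + G; 2 Z -> J; X + Z -> G + Q
- the earlier runs do not show the number of chains; that part of a forecast is a guess
- percentages count the whole charge, also what has not yet gone in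

1. average number of monomer units in a chain (chains begun, living or dead) at 5.0 min
2. part of the X that has reacted at 5.0 min

Take the last noon reading of X and multiply it by the noon charge:

floor = 54.8% × 15 mM = 8.22 mM

This is the floor, the cX that stands once the readings stop changing (the equilibrium monomer concentration). Autumn gives 8.24 mM. Dawn, with 0.30 mM of Z against 0.20 mM, gives 8.34 mM. With readings scattering by 0.5 percentage points, that is no clear move, so keep Z at 0.20 mM and reckon c from the X charge. Noon, with the same Z, reads Q 45.3% at 3.00 min and 45.1% at 5.00 min, and dawn, with the same X charge, reads Q 59.3% at 2.50 min and 59.6% at 5.00 min, so stop the flask at 5.0 min.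

My reckoning for the flask, with each Z beginning at most one chain:

c = 1 − floor/cX charged = 58.9%

dp ≥ (cX charged − floor)/cZ charged = 58.9

The forecast gives c 59% and dp 65, on the words “I guess about 90% of Z starts chains”.

The flask gives c 58.9% and dp 114.

    Q + G → X + G, rate k1*[G] as long as [Q] is above zero (k = 6.00 /s)
    X + G → Q + G, rate k2*[G]*[X] (k = 730 /M/s)
    2 Z → J (k = 360 /M/s)
    X + Z → G + Q (k = 65.0 /M/s)

In the flask at 5.00 min, the half-life of X by its passing into Q is 0.15 min, shorter than the 5.0 min of the run. X stands at 41.2% at 2.50 min and 41.1% at 5.00 min, while G stands at 0.103 mM, about half of the Z charged, and the charge less the floor, divided by that G, comes to 114. In the neighbour charged with 34 mM of X, the floor reckons c at 75.8%, and that neighbour stands at 75.8%.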